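## Retrosynthetic overview
1. Ring A, the ten-membered carbocycle, is closed last by ring-closing metathesis at the Z C1=C10 olefin of a butenolide that carries a vinyl and an isopropenyl terminus.
2. Ring B, the butenolide, is closed first. This is the key step: one palladium-catalysed oxidative hydroxy-carbonylation of an α-allenol makes both C–O bonds (C13–OH from water, lactone O6–C12) and brings in C12 as CO.
3. The allenol comes from an enal (C1–C6) and a propargylic boronate (C7–C11, C13). The C6–C7 bond forms by acid-catalysed propargylboration, which sets C6.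
4. C3 is set by allylboration of a C5 enal acetal. C9 is set by propargylation of methacrolein, followed by a one-carbon boron homologation.
5. Both acetates are installed on the fragments. No protecting-group steps are needed and C13–OH is born free.

Assumptions: atom labels C1–C15 are the germacrane numbers of the target (C6 lactone carbinol, C12 lactone carbonyl, C13 CH2OH), and compounds 1, 2, 7, 8, 11 and (S)-TRIP are taken as catalogue chemicals.

## Route

Step 1
Reactants: 1 (E)-4,4-dimethoxy-2-methylbut-2-enal; 2 allylboronic acid pinacol ester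
Product: 4 (2E,4S)-1,1-dimethoxy-3-methylhepta-2,6-dien-4-ol, via boric ester 3 (not isolated)
Conditions: (S)-TRIP (5 mol %), 4 Å MS, toluene, −30 °C; aq. NaHCO3 work-up
Reagents that add atoms: none
Why: Chiral phosphoric acid-catalysed allylboration runs through a closed chair transition state in which (S)-TRIP shields the Re face, so allyl adds to the Si face of the enal and sets C3 as S, while the acetal is inert under anhydrous, weakly acidic conditions.

Step 2
Reactants: 4 (2E,4S)-1,1-dimethoxy-3-methylhepta-2,6-dien-4-ol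
Product: 5 (2E,4S)-1,1-dimethoxy-3-methylhepta-2,6-dien-4-yl acetate
Conditions: Ac2O, pyridine, DMAP (5 mol %), CH2Cl2, 0 °C to rt
Reagents that add atoms: acetic anhydride, CC(=O)OC(C)=O
Why: DMAP-catalysed O-acetylation of a secondary allylic alcohol touches neither C3 nor the acetal.

Step 3
Reactants: 5 (2E,4S)-1,1-dimethoxy-3-methylhepta-2,6-dien-4-yl acetate
Product: 6 (2E,4S)-4-acetoxy-3-methylhepta-2,6-dienal
Conditions: PPTS (10 mol %), acetone–H2O 10:1, rt
Reagents that add atoms: water, O
Why: Acetal hydrolysis of an allylic dimethyl acetal is far faster than loss of the allylic acetate, and the E geometry prevents any cyclisation of the enal.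

Step 4
Reactants: 7 methacrolein; 8 allenylboronic acid pinacol ester
Product: 10 (3S)-2-methylhex-1-en-5-yn-3-ol, via boric ester 9 (not isolated)
Conditions: (S)-TRIP (5 mol %), 4 Å MS, toluene, −20 °C; aq. NaHCO3 work-up
Reagents that add atoms: none
Why: Chiral phosphoric acid-catalysed propargylation (SE2′ addition of the allenylboronate through a closed six-membered transition state) attacks the Si face of methacrolein and sets C9 as S.

Step 5
Reactants: 10 (3S)-2-methylhex-1-en-5-yn-3-ol; 11 2-(iodomethyl)-4,4,5,5-tetramethyl-1,3,2-dioxaborolane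
Product: 14 (3S)-2-methyl-7-(4,4,5,5-tetramethyl-1,3,2-dioxaborolan-2-yl)hept-1-en-5-yn-3-yl acetate, via dilithium salt 12 (not isolated), via lithium alkoxide 13 (not isolated)
Conditions: n-BuLi (2.05 equiv), THF, −78 °C; 11, −78 °C to rt; Ac2O (1.2 equiv), 0 °C
Reagents that add atoms: acetic anhydride, CC(=O)OC(C)=O
Why: In this Matteson-type homologation the alkynyllithium adds to boron, a 1,2-metallate shift expels iodide to give the propargylic boronate (C13), and the remaining alkoxide is acetylated in the same flask without touching C9.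

Step 6
Reactants: 6 (2E,4S)-4-acetoxy-3-methylhepta-2,6-dienal; 14 (3S)-2-methyl-7-(4,4,5,5-tetramethyl-1,3,2-dioxaborolan-2-yl)hept-1-en-5-yn-3-yl acetate
Product: 16 (4S,5E,7R,10S)-8-ethenylidene-7-hydroxy-5,11-dimethyldodeca-1,5,11-triene-4,10-diyl diacetate, via boric ester 15 (not isolated)
Conditions: (S)-TRIP (10 mol %), 4 Å MS, toluene, −30 to 0 °C; aq. NaHCO3 work-up
Reagents that add atoms: none
Why: Phosphoric acid-catalysed propargylboration (allenylation) reacts at the γ-alkyne carbon through a closed transition state, which forms C6–C7 and the 1,1-disubstituted allene C7=C11=C13, and Si-face attack under (S)-TRIP sets C6 as R.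

Step 7
Reactants: 16 (4S,5E,7R,10S)-8-ethenylidene-7-hydroxy-5,11-dimethyldodeca-1,5,11-triene-4,10-diyl diacetate
Product: 17 (5R)-5-[(1E,3S)-3-acetoxy-2-methylhexa-1,5-dien-1-yl]-4-[(2S)-2-acetoxy-3-methylbut-3-en-1-yl]-3-(hydroxymethyl)furan-2(5H)-one
Conditions: Pd(O2CCF3)2 (5 mol %), p-benzoquinone (1.2 equiv), CO (1 atm), THF–H2O 10:1, 0 °C to rt
Reagents that add atoms: carbon monoxide, [C-]#[O+]; water, O
Why: Proposed new method: divalent palladium is held by the C6 hydroxyl on the C6 side of the in-plane terminal allene π bond (C11=C13), so water attacks C13 from the opposite side (anti hydroxypalladation, first C–O bond), which places the σ-vinyl C11–Pd bond cis to C6 and denies the C6–OH the anti trajectory it would need for the usual 5-endo closure to a 2,5-dihydrofuran; CO insertion and capture of the acylpalladium by the C6–OH (second C–O bond, closes ring B, C6 untouched) release zerovalent palladium, which benzoquinone reoxidises; the allene is the best π ligand in the molecule; the closest known reaction types are the PdCl2/CuCl2 alkoxy-alkoxycarbonylation of allenes to 2-(alkoxymethyl)acrylates, Wacker-type oxypalladation/carbonylative lactonisation of alkenols, and hydroxyl-assisted oxidative carbonylation of allenes.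

Step 8
Reactants: 17 (5R)-5-[(1E,3S)-3-acetoxy-2-methylhexa-1,5-dien-1-yl]-4-[(2S)-2-acetoxy-3-methylbut-3-en-1-yl]-3-(hydroxymethyl)furan-2(5H)-one
Product: 18 (3S,6R,9S)-3,9-diacetoxy-13-hydroxygermacra-1(10)Z,4E,7(11)-trien-12,6-olide (CNP0328753.1)
Conditions: second-generation Grubbs catalyst (10 mol %, slow addition), tetrafluoro-1,4-benzoquinone (20 mol %), toluene (1 mM), 60 °C, argon sparge
Reagents that add atoms: none
Why: In this ring-closing metathesis ruthenium loads on the monosubstituted C1 vinyl group and closes on the isopropenyl group with loss of ethene, and a ten-membered 1,5-diene that already holds the E C4=C5 olefin takes the new trisubstituted olefin as the less strained Z isomer.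

## Compound list
1 | (E)-4,4-dimethoxy-2-methylbut-2-enal | COC(OC)/C=C(\C)C=O | starting material
2 | allylboronic acid pinacol ester | C=CCB1OC(C)(C)C(C)(C)O1 | starting material
3 | pinacol boric ester of 4 | COC(OC)/C=C(\C)[C@@H](OB1OC(C)(C)C(C)(C)O1)CC=C | intermediate
4 | (2E,4S)-1,1-dimethoxy-3-methylhepta-2,6-dien-4-ol | COC(OC)/C=C(\C)[C@@H](O)CC=C | intermediate
5 | (2E,4S)-1,1-dimethoxy-3-methylhepta-2,6-dien-4-yl acetate | COC(OC)/C=C(\C)[C@@H](OC(C)=O)CC=C | intermediate
6 | (2E,4S)-4-acetoxy-3-methylhepta-2,6-dienal | O=C/C=C(\C)[C@@H](OC(C)=O)CC=C | intermediate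
7 | methacrolein | C=C(C)C=O | starting material
8 | allenylboronic acid pinacol ester | C=C=CB1OC(C)(C)C(C)(C)O1 | starting material
9 | pinacol boric ester of 10 | CC1(C)OB(O[C@H](C(C)=C)CC#C)OC1(C)C | intermediate
10 | (3S)-2-methylhex-1-en-5-yn-3-ol | O[C@H](C(C)=C)CC#C | intermediate
11 | 2-(iodomethyl)-4,4,5,5-tetramethyl-1,3,2-dioxaborolane | ICB1OC(C)(C)C(C)(C)O1 | starting material
12 | dilithium salt of 10 (O-lithio, C-lithio) | [Li]O[C@H](C(C)=C)CC#C[Li] | intermediate
13 | lithium alkoxide of the homologated propargylic boronate | [Li]O[C@H](C(C)=C)CC#CCB1OC(C)(C)C(C)(C)O1 | intermediate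
14 | (3S)-2-methyl-7-(4,4,5,5-tetramethyl-1,3,2-dioxaborolan-2-yl)hept-1-en-5-yn-3-yl acetate | CC(=O)O[C@H](C(C)=C)CC#CCB1OC(C)(C)C(C)(C)O1 | intermediate
15 | pinacol boric ester of 16 | C=C=C(C[C@H](OC(C)=O)C(C)=C)[C@H](OB1OC(C)(C)C(C)(C)O1)/C=C(\C)[C@@H](OC(C)=O)CC=C | intermediate
16 | (4S,5E,7R,10S)-8-ethenylidene-7-hydroxy-5,11-dimethyldodeca-1,5,11-triene-4,10-diyl diacetate | C=C=C(C[C@H](OC(C)=O)C(C)=C)[C@H](O)/C=C(\C)[C@@H](OC(C)=O)CC=C | intermediate
17 | (5R)-5-[(1E,3S)-3-acetoxy-2-methylhexa-1,5-dien-1-yl]-4-[(2S)-2-acetoxy-3-methylbut-3-en-1-yl]-3-(hydroxymethyl)furan-2(5H)-one | O=C1O[C@H](/C=C(\C)[C@@H](OC(C)=O)CC=C)C(C[C@H](OC(C)=O)C(C)=C)=C1CO | intermediate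
18 | (3S,6R,9S)-3,9-diacetoxy-13-hydroxygermacra-1(10)Z,4E,7(11)-trien-12,6-olide | CC(=O)O[C@H]1CC2=C(CO)C(=O)O[C@@H]2/C=C(\C)[C@@H](OC(C)=O)C/C=C\1C | target

## Step count and risks
Total step count: 8.
Longest linear sequence: 6 (steps 1, 2, 3, 6, 7, 8).

**Step 7 (the new step).**
- Risks: 5-endo attack of the C6–OH on C13, which gives a 2,5-dihydrofuran-3-carboxylic acid. Wacker oxidation of the C1 vinyl group is also possible. Benzoquinone may be wasted through oxidation of CO by water.
- The fallback uses known chemistry. It sets out from 16 and comes back at 17.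
- Iodohydroxylation of the allenol with I2 in aqueous acetone puts iodine on the central carbon C11 and hydroxyl on C7 and gives the iodo diol F1 (C7 epimers, of no consequence).
- Carbonylative lactonisation of the vinyl iodide with the C6 hydroxyl (Pd(PPh3)4, CO 1 atm, K2CO3, THF) gives the α-methylene-β-hydroxy lactone F2.
- Re2O7-catalysed 1,3-transposition of the tertiary allylic alcohol then moves the oxygen from C7 to C13 and the double bond into the ring, which is 17.

**Step 8.**
- Risks: oligomerisation or no closure because the butenolide stiffens the chain, and ruthenium hydride isomerisation of the allylic alcohol.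
- The fallback inverts the ring order, with ring A first and ring B last. It sets out from 6 and 7 and comes back at 18.
- Catalytic asymmetric Nozaki–Hiyama 2-bromoallylation of 7 with 2,3-dibromopropene (CrCl2, chiral oxazoline–sulfonamide ligand, Mn) gives the bromo alcohol F3. Acetylation gives the bromo acetate F4.
- Nozaki–Hiyama–Kishi coupling with 6 (CrCl2, NiCl2 cat., DMF) gives the bis-allylic alcohol F5, and the C6 epimer is removed by chromatography.
- Ring-closing metathesis of this flexible tetraene gives the macrocyclic alcohol F6.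
- Acryloyl chloride and Et3N give the acrylate F7. A Morita–Baylis–Hillman reaction with aqueous formaldehyde and DABCO gives the 2-(hydroxymethyl)acrylate F8.
- A second ring-closing metathesis between the two 1,1-disubstituted olefins closes the butenolide to 18.

**Step 6.**
- Risks: mismatched or weak facial control at C6, and boronate loss by protodeboronation.
- The fallback moves the stereocontrol from the addition to a ketone reduction. It sets out from 6 and 14 and comes back at 16.
- The uncatalysed addition in toluene at rt gives the C6-epimeric allenol mixture F9.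
- Dess–Martin periodinane gives the allenyl dienyl ketone F10.
- Reduction with catecholborane and the 2-methyl-CBS-oxazaborolidine enantiomer that delivers the R carbinol gives 16.

## Further compounds
F1 | step 7 | (4S,5E,7R,10S)-7,8-dihydroxy-8-(1-iodoethenyl)-5,11-dimethyldodeca-1,5,11-triene-4,10-diyl diacetate (C8 epimers) | C=C(I)C(O)(C[C@H](OC(C)=O)C(C)=C)[C@H](O)/C=C(\C)[C@@H](OC(C)=O)CC=C
F2 | step 7 | (5R)-5-[(1E,3S)-3-acetoxy-2-methylhexa-1,5-dien-1-yl]-4-[(2S)-2-acetoxy-3-methylbut-3-en-1-yl]-4-hydroxy-3-methylideneoxolan-2-one (C4 epimers) | C=C1C(=O)O[C@H](/C=C(\C)[C@@H](OC(C)=O)CC=C)C1(O)C[C@H](OC(C)=O)C(C)=C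
F3 | step 8 | (3S)-5-bromo-2-methylhexa-1,5-dien-3-ol | O[C@H](C(C)=C)CC(Br)=C
F4 | step 8 | (3S)-5-bromo-2-methylhexa-1,5-dien-3-yl acetate | CC(=O)O[C@H](C(C)=C)CC(Br)=C
F5 | step 8 | (4S,5E,7R,10S)-7-hydroxy-5,11-dimethyl-8-methylidenedodeca-1,5,11-triene-4,10-diyl diacetate | C=C(C[C@H](OC(C)=O)C(C)=C)[C@H](O)/C=C(\C)[C@@H](OC(C)=O)CC=C
F6 | step 8 | (3S,6R,9S)-3,9-diacetoxy-6-hydroxy-7-methylidene-4,10-dimethylcyclodeca-1(10)Z,4E-diene (germacrane numbering) | CC(=O)O[C@H]1CC(=C)[C@H](O)/C=C(\C)[C@@H](OC(C)=O)C/C=C\1C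
F7 | step 8 | C6 acrylate of F6 | CC(=O)O[C@H]1CC(=C)[C@H](OC(=O)C=C)/C=C(\C)[C@@H](OC(C)=O)C/C=C\1C
F8 | step 8 | C6 2-(hydroxymethyl)acrylate of F6 | CC(=O)O[C@H]1CC(=C)[C@H](OC(=O)C(=C)CO)/C=C(\C)[C@@H](OC(C)=O)C/C=C\1C
F9 | step 6 | (4S,5E,10S)-8-ethenylidene-7-hydroxy-5,11-dimethyldodeca-1,5,11-triene-4,10-diyl diacetate (both C7 epimers) | C=C=C(C[C@H](OC(C)=O)C(C)=C)C(O)/C=C(\C)[C@@H](OC(C)=O)CC=C
F10 | step 6 | (4S,5E,10S)-8-ethenylidene-5,11-dimethyl-7-oxododeca-1,5,11-triene-4,10-diyl diacetate | C=C=C(C[C@H](OC(C)=O)C(C)=C)C(=O)/C=C(\C)[C@@H](OC(C)=O)CC=C
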